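**Assumptions**
- Cudraphenone D has no stereocentre, and both alkenes end in CMe2, so there is no E/Z isomerism. The molecule is achiral and "single enantiomer" is moot, so nothing stereochemical has to be set or preserved.
- Compounds 1, 2, 4 and 5 are taken as catalogue chemicals. If 4 is unavailable, it is one Fischer esterification from 2-bromo-3-hydroxybenzoic acid.

## Retrosynthetic overview
1. Avoided: joining two preformed arenes (Friedel–Crafts/Hoesch acylation of phloroglucinol, or ArLi + ArCHO then oxidation) followed by unselective C-prenylation of the phloroglucinol.
2. Key disconnection: ring B is built de novo. Breaking the ring-B bond between the aroyl-bearing carbon and the C(OH) next to the prenyl carbon gives a linear C2-prenylated tetraketide ester. That ester is equivalent to its lactone, a 6-phenacyl-4-hydroxy-3-prenyl-2-pyrone that is an isomer of the target (both C23H26O5). The forward step is a biomimetic, benzophenone-synthase-type Claisen cyclisation.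
3. The pyrone comes from the C6-methyl dianion of 3-prenyl-triacetic acid lactone and methyl 3-hydroxy-2-prenylbenzoate (crossed Claisen).
4. Each prenyl is installed before the coupling, where regiochemistry is unambiguous: Pd π-prenyl alkylation at C3 of triacetic acid lactone, and Stille prenylation of methyl 2-bromo-3-hydroxybenzoate.
5. Ring order: ring A is purchased, the 2-pyrone is purchased as a masked C6 polyketide, and carbocyclic ring B is formed last by pyrone opening and reclosure. No protecting groups are used.

## Route

**Step 1**
Reactants: 1, triacetic acid lactone (4-hydroxy-6-methyl-2H-pyran-2-one); 2, prenyl acetate (3-methylbut-2-en-1-yl acetate)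
Product: 3, 4-hydroxy-6-methyl-3-(3-methylbut-2-en-1-yl)-2H-pyran-2-one
Conditions: 1 (1.5 equiv), 2 (1.0 equiv), Pd(PPh3)4 (3 mol %), DBU (1.5 equiv), THF/toluene, 65 °C, Ar; citric acid work-up
Reagents that add atoms: prenyl acetate, CC(C)=CCOC(C)=O
Why: In this Tsuji–Trost allylation the soft pyronate (pKa about 5) attacks the unhindered CH2 terminus of the 1,1-dimethyl-π-allyl-Pd complex to give the linear prenyl group at C3; any kinetic 4-O-prenyl ether re-ionises under Pd(0) and funnels to the irreversible C3 product, excess 1 suppresses 3,3-diprenylation, and no stereocentre is formed.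

**Step 2**
Reactants: 4, methyl 2-bromo-3-hydroxybenzoate; 5, tributyl(3-methylbut-2-en-1-yl)stannane
Product: 6, methyl 3-hydroxy-2-(3-methylbut-2-en-1-yl)benzoate
Conditions: 5 (1.3 equiv), Pd(PPh3)4 (5 mol %), degassed DMF, 100 °C; aq KF work-up
Reagents that add atoms: tributyl(prenyl)stannane, CCCC[Sn](CCCC)(CCCC)CC=C(C)C
Why: In this Migita–Kosugi–Stille allyl–aryl coupling the ortho ester activates the C–Br bond for oxidative addition, the neutral conditions tolerate the free phenol and the ester, and reductive elimination from the aryl(prenyl)Pd species forms the C–C bond at the less hindered CH2 terminus, which fixes the 1,2,3-pattern of ring A without any regiochemical ambiguity.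

**Step 3**
Reactants: 3, 3-prenyl-triacetic acid lactone; 6, methyl 3-hydroxy-2-prenylbenzoate
Product: 7, 4-hydroxy-6-{2-[3-hydroxy-2-(3-methylbut-2-en-1-yl)phenyl]-2-oxoethyl}-3-(3-methylbut-2-en-1-yl)-2H-pyran-2-one
Conditions: 3 (2.2 equiv), LDA (4.5 equiv), THF/DMPU (6:1), −78 to −20 °C; then the Li phenoxide of 6 [6 (1.0 equiv), LiHMDS (1.05 equiv), THF, −78 °C], −78 to 0 °C; AcOH quench, aq citric acid; excess 3 recovered
Reagents that add atoms: none beyond reactants 3 and 6 (MeOH is lost)
Why: This is a crossed Claisen acylation of a 4-oxido-2-pyrone C6-methyl dianion with a non-enolisable aryl ester, in which the exocyclic carbanion is the most nucleophilic site, the second equivalent of dianion deprotonates the product and so prevents over-addition, and pre-forming the phenoxide both masks the OH and lowers the acidity of the adjacent benzylic/allylic CH2, which disfavours toluate-type lateral deprotonation.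

**Step 4 (key step)**
Reactants: 7, the pyrone tetraketide
Product: 8, cudraphenone D, [3-hydroxy-2-(3-methylbut-2-en-1-yl)phenyl][2,4,6-trihydroxy-3-(3-methylbut-2-en-1-yl)phenyl]methanone
Conditions: Mg(OMe)2 (8 equiv), degassed MeOH, reflux, Ar, 12–24 h; cold 1 M HCl to pH 3–4, rapid EtOAc extraction
Reagents that add atoms: none (net isomerisation, C23H26O5 to C23H26O5; methoxide adds at the lactone carbonyl and is expelled again)
Why: This is the biomimetic pyrone-to-acylphloroglucinol rearrangement (Mg-templated lactone methanolysis to the methyl 3,5,7-trioxoheptanoate, intramolecular Claisen/Dieckmann attack of the C6 carbanion on the C1 ester, then tautomerisation), a known reaction type for 6-(2-oxoalkyl)-4-hydroxy-2-pyrones; non-hydrolytic methoxide keeps C1 as an acylating ester, while the rival C2-to-C7 aldol (resorcylate) mode would create a quaternary prenyl-bearing C2 that cannot aromatise directly and would have to attack an ortho-substituted aryl ketone, so aromatisation to 8 is the favoured thermodynamic sink, and no stereocentre is formed.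

Atom map for ring B (pyrone atom → ring-B position):

| Pyrone atom in 7 | Ring-B position in 8 |
|---|---|
| C2 (lactone C=O) | C–OH ortho to the ketone |
| C3 (prenyl) | prenyl carbon |
| C4 (OH) | para C–OH |
| C5 (H) | the single Ar–H |
| C6 (ring O) | second ortho C–OH |
| exocyclic CH2 | aroyl-bearing carbon |

Going round the ring this reads aroyl / OH / prenyl / OH / H / OH, which matches the target SMILES.

## Compound list
| No. | Name | SMILES | Role |
|---|---|---|---|
| 1 | Triacetic acid lactone (4-hydroxy-6-methyl-2H-pyran-2-one) | CC1=CC(O)=CC(=O)O1 | starting material |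
| 2 | Prenyl acetate | CC(C)=CCOC(C)=O | starting material |
| 3 | 4-Hydroxy-6-methyl-3-prenyl-2H-pyran-2-one | CC1=CC(O)=C(CC=C(C)C)C(=O)O1 | intermediate |
| 4 | Methyl 2-bromo-3-hydroxybenzoate | COC(=O)c1cccc(O)c1Br | starting material |
| 5 | Tributyl(3-methylbut-2-en-1-yl)stannane | CCCC[Sn](CCCC)(CCCC)CC=C(C)C | starting material |
| 6 | Methyl 3-hydroxy-2-prenylbenzoate | COC(=O)c1cccc(O)c1CC=C(C)C | intermediate |
| 7 | 4-Hydroxy-6-[2-(3-hydroxy-2-prenylphenyl)-2-oxoethyl]-3-prenyl-2H-pyran-2-one | CC(C)=CCc1c(O)cccc1C(=O)CC1=CC(O)=C(CC=C(C)C)C(=O)O1 | intermediate |
| 8 | Cudraphenone D (achiral) | CC(C)=CCc1c(O)cccc1C(=O)c1c(O)cc(O)c(CC=C(C)C)c1O | target |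

## Summary
Total step count: 4.
Longest linear sequence: 3 (Step 1 or Step 2, then Step 3, then Step 4).

**Three steps most likely to fail**
1. **Step 4.**
   - Risk: the doubly deprotonated, C3-substituted pyrone may resist methanolysis. The open triketo ester may instead undergo retro-Claisen cleavage or γ-pyrone formation.
   - Fallback: generate the open-chain ester without nucleophilic lactone opening. Acylate the dianion of 2,2-dimethyl-6-(2-oxopropyl)-5-prenyl-1,3-dioxin-4-one with 6. Thermolyse the resulting diketo-dioxinone (toluene, 110 °C, MeOH) through its acylketene to the methyl triketo ester, then cyclise that isolated ester with base in a separate operation.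
2. **Step 3.**
   - Risk: proton transfer from the benzylic/allylic CH2 of 6 to the dianion, or sluggish attack on the ortho-substituted phenoxide ester.
   - Fallback: change the oxidation level of the electrophile. Add the dianion of 3 to 3-hydroxy-2-prenylbenzaldehyde, made from commercial 2-bromo-3-hydroxybenzaldehyde by the same prenylation. Carbonyl addition should outrun proton transfer. Then oxidise the benzylic carbinol (MnO2) to 7.
3. **Step 2.**
   - Risk: the di-ortho-substituted bromide bearing a free phenol may give slow coupling, some γ-coupled (reverse-prenyl) product, or alkene migration.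
   - Fallback: build the C2 side chain by sigmatropy instead of cross-coupling. O-allylate methyl 3-hydroxybenzoate and run a thermal aromatic Claisen rearrangement, where the meta ester directs mainly to C2 to give methyl 2-allyl-3-hydroxybenzoate. Then convert allyl to prenyl by cross-metathesis with 2-methyl-2-butene (Grubbs II) to reach 6.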